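The numbers in the tables stem from a simulated flask with made-up constants; scatter was added.

A product excess that sinks with time invites the verdict of weak exchange between the substrates. The ochre flask shows such a sink: its excess reads 44.6% at 3.00 h and 17.3% at 10.0 h.

| flask | left-handed substrate | right-handed substrate | solid reagent | racemization catalyst | impurity | remark | time |
|---|---|---|---|---|---|---|---|
| ochre | 46 mM | 46 mM | 4 equiv | 0.53 mol% | 27 µM | the very flask that is asked about, followed so far |  |
| amber | 46 mM | 46 mM | 4 equiv | 0.53 mol% | 40 µM | run made earlier |  |
| flask | 46 mM | 46 mM | 4.00 equiv | 0.53 mol% | 27 µM |  | 20 h |

| run | time / h | left-handed product / % | right-handed product / % |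
|---|---|---|---|
| ochre | 1.50 | 11.3 | 3.6 |
| ochre | 3.00 | 19.6 | 7.5 |
| ochre | 5.00 | 27.9 | 15.7 |
| ochre | 6.00 | 33.1 | 18.7 |
| ochre | 8.00 | 37.6 | 24.8 |
| ochre | 10.0 | 41.3 | 29.1 |
| amber | 0.500 | 2.0 | 0.8 |
| amber | 1.50 | 10.2 | 3.6 |
| amber | 3.00 | 20.1 | 8.6 |
| amber | 4.00 | 25.2 | 12.0 |
| amber | 6.00 | 32.3 | 18.7 |
| amber | 8.00 | 37.0 | 24.5 |

(readings scatter by 0.5 percentage points)

- left-handed product and right-handed product together, in percent of the left-handed substrate and right-handed substrate charged together, at 20 h
- excess of left-handed product over right-handed product in the product at 20 h
- whether the exchange between left-handed substrate and right-handed substrate keeps pace with the reaction: how far the product's excess at 20 h gets from its value without exchange to its value with instant exchange (above 80% keeps pace, below 20% hardly takes part, else lags behind)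

- partner is single-handed; left-handed substrate and right-handed substrate are mirror images of each other, charged as a racemate, each of them at the stated concentration
- solid reagent is a solid; its amount is given per volume of the solution
- at the start none of the solid reagent is in solution
- an excess is below zero if the other one leads
- the handed part of partner does not stay in what it makes, so the products of the two hands are mirror images too

To test that verdict I take one number two ways: the decay constant of the unreacted substrate, both hands summed, late in the ochre run.

The first way assumes plain resolution, with each hand emptying its own pool. The ochre readings at 3.00 h give 0.166 h⁻¹ for the left hand and 0.0542 h⁻¹ for the right. By 10.0 h the left pool is thinned, so the mixture should decay at 0.0817 h⁻¹.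

The second way reads the sum directly. My carried quantity is the sum constant, the pseudo-first-order constant of the fraction of the charge not yet product. It cannot see which hand a product carries. Between 5.00 h and 10.0 h the ochre flask gives 0.129 h⁻¹, and the stretch before it, from 3.00 h, gives 0.128 h⁻¹.

The two ways part, by more than a scatter of 0.5 percentage points per reading can explain. The first way is the one that cheats: a sum constant that holds steady across the two stretches fits substrate pools that stay mixed, so I read the sinking excess as products changing hands. Carrying the sum constant from 10.0 h to 20 h, I commit to a yield of 91.8%, with the exchange keeping pace.

The forecast gives 88%, an excess of 9%, and an exchange that hardly takes part: “The pattern looks like plain kinetic resolution with little exchange.” It differs from my reckoning in yield and in pace.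

The flask gives 92.8% and an excess of 4.28%, and the exchange keeps pace, getting 90% of the way from the excess without exchange to the excess with instant exchange.

    solid reagent ⇌ partner, rate k1*(cs1 - [partner]) while solid is left; crystals form when [partner] > cs1 (solubility = 16.0 mM, k = 0.0460 min⁻¹)
    partner + left-handed substrate → left-handed product (k = 0.280 M⁻¹ min⁻¹)
    left-handed substrate + racemization catalyst ⇌ right-handed substrate + racemization catalyst, rate k3*[racemization catalyst]*[left-handed substrate] forward; the back reaction follows from the equilibrium constant (k = 17.0 M⁻¹ min⁻¹)
    racemization catalyst + impurity → spent catalyst (k = 6900 M⁻¹ min⁻¹)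
    left-handed product ⇌ right-handed product (k = 0.00200 min⁻¹)
    partner + right-handed substrate → right-handed product (k = 0.0670 M⁻¹ min⁻¹)

Over its whole 20 h this flask has a sum constant of 0.131 h⁻¹. The neighbouring flask, with 0.13 mol% of racemization catalyst and the other charges unchanged, yields 87.5%, so the same reckoning gives it 0.104 h⁻¹, less than this flask's. The neighbouring flask's product excess is 0.190%, lower than this flask's. Yet its substrates have come apart, with left-handed substrate at 1.93% of the charge and right-handed substrate at 10.6%.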